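The readings are calculated on assumed constants, and the scatter is random.

Two questions stand, and both need the place where first end groups stop in the flask before they need any rate.

in all of them: second end groups 0.137 M

| charge | first end groups | protic impurity | remark | time |
|---|---|---|---|---|
| Friday's | 0.070 M | 0.042 M | run made earlier |  |
| Thursday's | 0.11 M | 0.042 M | run made earlier |  |
| Monday's | 0.14 M | 0.063 M | run made earlier |  |
| flask | 0.14 M | 0.0420 M |  | 30 h |

| run | time / h | over-reaction product / % | rings / % | links / % | first end groups / % |
|---|---|---|---|---|---|
| Friday's | 8.00 | 4.8 | 52.9 | 22.8 | 20.3 |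
| Friday's | 15.0 | 10.6 | 63.6 | 21.0 | 4.9 |
| Friday's | 25.0 | 17.1 | 66.7 | 15.4 | 0 |
| Friday's | 30.0 | 20.0 | 67.1 | 12.3 | 0.9 |
| Thursday's | 4.00 | 1.8 | 37.5 | 16.7 | 44.7 |
| Thursday's | 10.0 | 7.3 | 59.4 | 20.2 | 18.0 |
| Thursday's | 20.0 | 10.3 | 69.0 | 14.4 | 5.2 |
| Thursday's | 30.0 | 15.5 | 73.3 | 12.4 | 0 |
| Monday's | 8.00 | 3.3 | 54.3 | 17.1 | 24.4 |
| Monday's | 15.0 | 9.8 | 67.9 | 15.0 | 10.2 |
| Monday's | 25.0 | 11.6 | 70.4 | 9.4 | 10.2 |
| Monday's | 30.0 | 12.6 | 70.7 | 7.3 | 6.7 |

(scatter of a reading: 1 percentage point)

- the earlier runs were read with a standard deviation of 1 percentage point

- the species in which most of what was charged as first end groups, at 30 h sits (first end groups / links / rings / over-reaction product)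
- the largest share itself, whichever of these holds it, in percent of the first end groups charged

Monday's run, charged with the flask's end groups, reads as stalled with first end groups near 8.45 %, the mean of its readings 10.2 % and 6.7 %. Counting the two end groups as used one for one and taking the stall as the end of its second end groups, this reckoning puts the part of them lost elsewhere at 0.00883 M, and this loss, assumed proportional to c(protic impurity), is reckoned as 0.00589 M for the flask. The number to carry is the usable equivalents E = 0.937, the c(second end groups) left after that loss per c(first end groups) charged. Below one, it marks second end groups as the limiting reagent and puts the stop of first end groups at an estimated 6.30 % in the flask.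

One number is not enough: Thursday's and Friday's charge ratios, 1.25 and 1.96, stand above one, and first end groups read 0 % and 0.9 %, yet rings read 73.3 % and 67.1 %. Monday's ring selectivity, rings per first end group reacted, reads 0.771, so this reckoning, assuming that selectivity carries over, estimates 72.2 % rings for the flask, the largest share, with 21.5 % for links and over-reaction product together.

The forecast says rings at 71 %: “Rings clearly hold the most”. At 30 h the flask gives rings at 71.4 %, with first end groups at 6.38 %, second end groups at 0 % and quenched reagent at 0.00593 M.

    links → over-reaction product (k = 5.98 × 10⁻⁴ min⁻¹)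
    second end groups + protic impurity → quenched reagent (k = 0.00409 M⁻¹ min⁻¹)
    first end groups + second end groups → links (k = 0.0110 M⁻¹ min⁻¹)
    first end groups + second end groups → rings, rate k4*[first end groups] as long as [second end groups] is above zero (k = 0.00221 min⁻¹)

The neighbouring flask, charged with 0.034 M of second end groups and otherwise alike, forms 3.11 × 10⁻⁴ M of quenched reagent by 30.0 h, so its E is 0.241 and first end groups should stop at 75.9 %. They stand at 76 %, and first end groups now hold the most. Rings in that flask reach 22.2 %, which is 0.924 of what reacted, against 0.763 in the flask itself, while over-reaction product there stands at 1.19 %.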